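## Retrosynthetic overview
1. Endgame on the esters: cleave the phenol acetate; place the 3-OAc through the cyclic orthoacetate of the cis-3,4-diol. The diol comes from convex-face OsO4 addition to C3=C4 of a 6-O-aroyl dauca-3,7-dien-10-ol.
2. C3=C4(i-Pr) comes from a C4 cyclopentanone by kinetic enol triflate formation and iron-catalysed coupling with i-PrMgCl.
3. Key disconnection C1–C10: the C10 aldehyde is reduced to its samarium ketyl (a nucleophilic carbonyl carbon). It adds 7-endo to C1, the β-carbon of a 2-substituted 3-methylcyclopentenone. This one step closes the seven-membered ring and sets C1 (quaternary), C5 and C10 from C6.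
4. The cyclisation substrate comes from a CBS-set C6 carbinol. Its dienone comes from the lithiated ketal of 2-bromo-3-methylcyclopentenone and 4-methyl-5,6-dihydropyran-2-one, whose ring fixes the Z geometry of C7=C8.
5. Ring order: the five-membered ring is bought; the seven-membered ring is formed in the key step.

Assumption: the SMILES is taken literally (cis-fused; H-5, 1-CH3, 3-OAc, 4-OH and 10-OH on one face of the flat drawing, 6-O-aroyl and i-Pr on the other); daucane numbering is used in the text (C1 = C–CH3, C3 = OAc, C4 = OH/i-Pr, C5 = ring-fusion H, C6 = O-aroyl, C7=C8, C10 = OH); 1, 3 and 15 are catalogue chemicals.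

## Route

Step 1
Reactants: 1 2-bromo-3-methylcyclopent-2-en-1-one
Product: 2 6-bromo-7-methyl-1,4-dioxaspiro[4.4]non-6-ene
Conditions: HOCH2CH2OH, p-TsOH (cat.), PhH, reflux, Dean–Stark
Reagents that add atoms: ethylene glycol, OCCO
Why: Acid-catalysed ketalisation masks the ketone so that the C–Br bond can be lithiated (α-ketovinyl anion equivalent), the α-bromine keeps the double bond in place, and no stereocentre is formed.

Step 2
Reactants: 2 6-bromo-7-methyl-1,4-dioxaspiro[4.4]non-6-ene; 3 4-methyl-5,6-dihydro-2H-pyran-2-one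
Product: 5 (2Z)-5-hydroxy-3-methyl-1-(7-methyl-1,4-dioxaspiro[4.4]non-6-en-6-yl)pent-2-en-1-one, via alkenyllithium 4 (not isolated)
Conditions: n-BuLi, THF, −78 °C; then 3, −78 °C; AcOH/THF quench at −78 °C
Reagents that add atoms: none
Why: Br/Li exchange followed by 1,2-addition to the δ-lactone stops at the lithium hemiketal at −78 °C and opens to the hydroxy ketone on quench (nucleophilic acyl substitution), and the ring of 3 has already fixed the Z geometry of C7=C8 that the seven-membered ring needs.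

Step 3
Reactants: 5 (2Z)-5-hydroxy-3-methyl-1-(7-methyl-1,4-dioxaspiro[4.4]non-6-en-6-yl)pent-2-en-1-one
Product: 7 2-[(1S,2Z)-1,5-dihydroxy-3-methylpent-2-en-1-yl]-3-methylcyclopent-2-en-1-one, via ketal diol 6 (not isolated)
Conditions: (R)-Me-CBS (20 mol %), catecholborane (2.5 equiv), PhMe, −78 °C; then 5 % aq oxalic acid, THF, 0 °C
Reagents that add atoms: water, O
Why: In this Corey–Bakshi–Shibata reduction the fully substituted, ketal-flanked cyclopentenyl group is the large substituent and the CH=C group the small one, so the (R)-catalyst gives the (S)-carbinol at C6 (catecholborane at −78 °C leaves the alkenes alone), and the allylic ketal then hydrolyses under mild acid faster than the doubly allylic alcohol ionises.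

Step 4
Reactants: 7 2-[(1S,2Z)-1,5-dihydroxy-3-methylpent-2-en-1-yl]-3-methylcyclopent-2-en-1-one
Product: 8 3-methyl-2-[(1S,2Z)-3-methyl-1,5-bis(triethylsilyloxy)pent-2-en-1-yl]cyclopent-2-en-1-one
Conditions: TESCl (2.5 equiv), imidazole, DMAP (cat.), DMF, 0 °C to rt
Reagents that add atoms: chlorotriethylsilane, CC[Si](Cl)(CC)CC
Why: Standard silylation of both hydroxyls caps O6, which prevents lactol formation with the later C10 aldehyde and supplies the bulky group that steers the cyclisation, and no stereocentre is touched.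

Step 5
Reactants: 8 3-methyl-2-[(1S,2Z)-3-methyl-1,5-bis(triethylsilyloxy)pent-2-en-1-yl]cyclopent-2-en-1-one
Product: 9 (3Z,5S)-3-methyl-5-(2-methyl-5-oxocyclopent-1-en-1-yl)-5-(triethylsilyloxy)pent-3-enal
Conditions: (COCl)2, DMSO, CH2Cl2, −78 to −40 °C; Et3N, −78 to −20 °C; cold pH 7 buffer
Reagents that add atoms: none
Why: Swern conditions oxidise a primary TES ether directly (the chlorosulfonium ion attacks the unhindered silyl ether oxygen, Et3SiCl leaves and the ylide collapses) while the secondary TES ether survives, so the β,γ-unsaturated aldehyde is unveiled in one operation and is kept cold to avoid conjugation.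

Step 6 (key step)
Reactants: 9 (3Z,5S)-3-methyl-5-(2-methyl-5-oxocyclopent-1-en-1-yl)-5-(triethylsilyloxy)pent-3-enal
Product: 11 (3aS,4S,8S,8aR)-4-hydroxy-3a,6-dimethyl-8-(triethylsilyloxy)-3,3a,4,5,8,8a-hexahydroazulen-1(2H)-one, via samarium ketyl 10 (not isolated)
Conditions: SmI2 (2.5 equiv), HMPA (10 equiv), t-BuOH (2 equiv), THF (5 mM, slow addition of 9), −78 °C; cold aq Rochelle salt
Reagents that add atoms: none
Why: In this SmI2 ketyl–olefin (carbonyl–enone) reductive cyclisation one electron turns the normally electrophilic C10 aldehyde carbon into a nucleophilic ketyl that adds 7-endo to C1, the electrophilic enone β-carbon, and a second electron gives the Sm(III) enolate; the chain swings over the enone face that leaves C6–H rather than OTES next to the C1 methyl (A1,3 strain, sets C1), the HMPA-solvated O–Sm points away from C5 and the five-membered ring (sets C10, OH cis to CH3), and C5 is protonated on the face not covered by the new ring (cis fusion).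

Step 7
Reactants: 11 (3aS,4S,8S,8aR)-4-hydroxy-3a,6-dimethyl-8-(triethylsilyloxy)-3,3a,4,5,8,8a-hexahydroazulen-1(2H)-one
Product: 12 (3aS,4S,8S,8aR)-4-hydroxy-3a,6-dimethyl-8-(triethylsilyloxy)-3,3a,4,5,8,8a-hexahydroazulen-1-yl trifluoromethanesulfonate
Conditions: LiHMDS (2.3 equiv), THF, −78 °C; PhNTf2 (1.2 equiv), −78 to 0 °C; H2O
Reagents that add atoms: N-phenylbis(trifluoromethanesulfonimide), O=S(=O)(N(c1ccccc1)S(=O)(=O)C(F)(F)F)C(F)(F)F
Why: In this kinetic enol triflate formation the first equivalent of base is taken by the OH and the second removes a proton from the open C3 methylene rather than the crowded tertiary C5–H, so there is no epimerisation or β-elimination of OTES, and PhNTf2 sulfonylates the enolate but not the hindered aliphatic lithium alkoxide.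

Step 8
Reactants: 12 (3aS,4S,8S,8aR)-4-hydroxy-3a,6-dimethyl-8-(triethylsilyloxy)-3,3a,4,5,8,8a-hexahydroazulen-1-yl trifluoromethanesulfonate
Product: 14 (3aS,4S,8S,8aR)-3a,6-dimethyl-1-(propan-2-yl)-3,3a,4,5,8,8a-hexahydroazulene-4,8-diol, via TES ether 13 (not isolated)
Conditions: i-PrMgCl (3 equiv, slow), Fe(acac)3 (10 mol %), THF/NMP, −30 to 0 °C; then 1 M HCl, MeOH, 0 °C to rt
Reagents that add atoms: isopropylmagnesium chloride, CC(C)[Mg]Cl
Why: Iron-catalysed Kumada-type cross-coupling joins alkenyl triflates to secondary alkyl Grignard reagents within minutes without isomerisation to n-propyl, the C10 alkoxide is carried as its magnesium salt, dilute acid then removes the allylic TES ether, and no stereocentre is touched.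

Step 9
Reactants: 14 (3aS,4S,8S,8aR)-3a,6-dimethyl-1-(propan-2-yl)-3,3a,4,5,8,8a-hexahydroazulene-4,8-diol; 15 4-acetoxybenzoyl chloride
Product: 16 (3aS,4S,8S,8aR)-4-hydroxy-3a,6-dimethyl-1-(propan-2-yl)-3,3a,4,5,8,8a-hexahydroazulen-8-yl 4-acetoxybenzoate
Conditions: 15 (1.1 equiv), pyridine, DMAP (cat.), CH2Cl2, −20 to 0 °C
Reagents that add atoms: none
Why: DMAP-catalysed acylation takes the allylic C6–OH in preference to the C10–OH, which is neopentyl-like next to the quaternary C1, and C6 keeps its configuration because no C–O bond is broken.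

Step 10
Reactants: 16 (3aS,4S,8S,8aR)-4-hydroxy-3a,6-dimethyl-1-(propan-2-yl)-3,3a,4,5,8,8a-hexahydroazulen-8-yl 4-acetoxybenzoate
Product: 17 (1R,2S,3aS,4S,8S,8aR)-1,2,4-trihydroxy-3a,6-dimethyl-1-(propan-2-yl)-1,2,3,3a,4,5,8,8a-octahydroazulen-8-yl 4-acetoxybenzoate
Conditions: OsO4 (5 mol %), NMO (1.3 equiv), acetone/H2O, 0 °C to rt; aq Na2SO3
Reagents that add atoms: osmium tetroxide, O=[Os](=O)(=O)=O; N-methylmorpholine N-oxide, C[N+]1([O-])CCOCC1; water, O
Why: In this Upjohn syn-dihydroxylation OsO4 adds to the more electron-rich, strained cyclopentene C3=C4 from the convex face of the cis-fused bicycle (the face of H-5 and the angular CH3), which sets both O3 and O4 on that face and pushes i-Pr to the concave face, while C7=C8 is deactivated by its allylic ester (the selectivity pattern known from geranyl acetate).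

Step 11
Reactants: 17 (1R,2S,3aS,4S,8S,8aR)-1,2,4-trihydroxy-3a,6-dimethyl-1-(propan-2-yl)-1,2,3,3a,4,5,8,8a-octahydroazulen-8-yl 4-acetoxybenzoate
Product: 19 (1R,2S,3aS,4S,8S,8aR)-2-acetoxy-1,4-dihydroxy-3a,6-dimethyl-1-(propan-2-yl)-1,2,3,3a,4,5,8,8a-octahydroazulen-8-yl 4-acetoxybenzoate, via cyclic orthoacetate 18 (not isolated)
Conditions: MeC(OMe)3 (5 equiv), CSA (5 mol %), CH2Cl2, rt; then 80 % aq AcOH, 0 °C to rt
Reagents that add atoms: trimethyl orthoacetate, COC(C)(OC)OC; water, O
Why: Only the cis-1,2-diol can form the five-membered cyclic orthoacetate, and its acid hydrolysis (orthoester opening) frees the tertiary O4–H and leaves the acetyl group on the secondary O3, so the isolated C10–OH needs no protection and no C–O bond at a stereocentre is broken.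

Step 12
Reactants: 19 (1R,2S,3aS,4S,8S,8aR)-2-acetoxy-1,4-dihydroxy-3a,6-dimethyl-1-(propan-2-yl)-1,2,3,3a,4,5,8,8a-octahydroazulen-8-yl 4-acetoxybenzoate
Product: 20 (1R,2S,3aS,4S,8S,8aR)-2-acetoxy-1,4-dihydroxy-3a,6-dimethyl-1-(propan-2-yl)-1,2,3,3a,4,5,8,8a-octahydroazulen-8-yl 4-hydroxybenzoate (CNP0146780.2)
Conditions: pyrrolidine (3 equiv), CH2Cl2, 0 °C to rt
Reagents that add atoms: none
Why: In this chemoselective aminolysis the aryl acetate is an activated ester and is cleaved far faster than the hindered secondary acetate or the benzoate, which becomes even less electrophilic once the phenol is free.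

## Compound list
1 | 2-bromo-3-methylcyclopent-2-en-1-one | CC1=C(Br)C(=O)CC1 | starting material
2 | 6-bromo-7-methyl-1,4-dioxaspiro[4.4]non-6-ene | CC1=C(Br)C2(CC1)OCCO2 | intermediate
3 | 4-methyl-5,6-dihydro-2H-pyran-2-one | CC1=CC(=O)OCC1 | starting material
4 | (7-methyl-1,4-dioxaspiro[4.4]non-6-en-6-yl)lithium | CC1=C([Li])C2(CC1)OCCO2 | intermediate
5 | (2Z)-5-hydroxy-3-methyl-1-(7-methyl-1,4-dioxaspiro[4.4]non-6-en-6-yl)pent-2-en-1-one | OCC/C(C)=C\C(=O)C1=C(C)CCC12OCCO2 | intermediate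
6 | (1S,2Z)-3-methyl-1-(7-methyl-1,4-dioxaspiro[4.4]non-6-en-6-yl)pent-2-ene-1,5-diol | OCC/C(C)=C\[C@H](O)C1=C(C)CCC12OCCO2 | intermediate
7 | 2-[(1S,2Z)-1,5-dihydroxy-3-methylpent-2-en-1-yl]-3-methylcyclopent-2-en-1-one | OCC/C(C)=C\[C@H](O)C1=C(C)CCC1=O | intermediate
8 | 3-methyl-2-[(1S,2Z)-3-methyl-1,5-bis(triethylsilyloxy)pent-2-en-1-yl]cyclopent-2-en-1-one | CC[Si](CC)(CC)OCC/C(C)=C\[C@H](O[Si](CC)(CC)CC)C1=C(C)CCC1=O | intermediate
9 | (3Z,5S)-3-methyl-5-(2-methyl-5-oxocyclopent-1-en-1-yl)-5-(triethylsilyloxy)pent-3-enal | O=CC/C(C)=C\[C@H](O[Si](CC)(CC)CC)C1=C(C)CCC1=O | intermediate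
10 | diiodosamarium(III) ketyl of 9 (radical at C10) | I[Sm](I)O[CH]C/C(C)=C\[C@H](O[Si](CC)(CC)CC)C1=C(C)CCC1=O | intermediate
11 | (3aS,4S,8S,8aR)-4-hydroxy-3a,6-dimethyl-8-(triethylsilyloxy)-3,3a,4,5,8,8a-hexahydroazulen-1(2H)-one | O=C1CC[C@]2(C)[C@@H](O)CC(C)=C[C@H](O[Si](CC)(CC)CC)[C@H]12 | intermediate
12 | (3aS,4S,8S,8aR)-4-hydroxy-3a,6-dimethyl-8-(triethylsilyloxy)-3,3a,4,5,8,8a-hexahydroazulen-1-yl trifluoromethanesulfonate | O=S(=O)(OC1=CC[C@]2(C)[C@@H](O)CC(C)=C[C@H](O[Si](CC)(CC)CC)[C@H]12)C(F)(F)F | intermediate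
13 | (3aS,4S,8S,8aR)-3a,6-dimethyl-1-(propan-2-yl)-8-(triethylsilyloxy)-3,3a,4,5,8,8a-hexahydroazulen-4-ol | CC(C)C1=CC[C@]2(C)[C@@H](O)CC(C)=C[C@H](O[Si](CC)(CC)CC)[C@H]12 | intermediate
14 | (3aS,4S,8S,8aR)-3a,6-dimethyl-1-(propan-2-yl)-3,3a,4,5,8,8a-hexahydroazulene-4,8-diol | CC(C)C1=CC[C@]2(C)[C@@H](O)CC(C)=C[C@H](O)[C@H]12 | intermediate
15 | 4-acetoxybenzoyl chloride | CC(=O)Oc1ccc(cc1)C(Cl)=O | starting material
16 | (3aS,4S,8S,8aR)-4-hydroxy-3a,6-dimethyl-1-(propan-2-yl)-3,3a,4,5,8,8a-hexahydroazulen-8-yl 4-acetoxybenzoate | CC(C)C1=CC[C@]2(C)[C@@H](O)CC(C)=C[C@H](OC(=O)c3ccc(OC(C)=O)cc3)[C@H]12 | intermediate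
17 | (1R,2S,3aS,4S,8S,8aR)-1,2,4-trihydroxy-3a,6-dimethyl-1-(propan-2-yl)-1,2,3,3a,4,5,8,8a-octahydroazulen-8-yl 4-acetoxybenzoate | O[C@H]1C[C@]2(C)[C@@H](O)CC(C)=C[C@H](OC(=O)c3ccc(OC(C)=O)cc3)[C@@H]2[C@]1(O)C(C)C | intermediate
18 | 3,4-O-(1-methoxyethylidene) cyclic orthoacetate of 17 (orthoester carbon unassigned) | COC1(C)O[C@H]2C[C@]3(C)[C@@H](O)CC(C)=C[C@H](OC(=O)c4ccc(OC(C)=O)cc4)[C@@H]3[C@]2(O1)C(C)C | intermediate
19 | (1R,2S,3aS,4S,8S,8aR)-2-acetoxy-1,4-dihydroxy-3a,6-dimethyl-1-(propan-2-yl)-1,2,3,3a,4,5,8,8a-octahydroazulen-8-yl 4-acetoxybenzoate | CC(=O)O[C@H]1C[C@]2(C)[C@@H](O)CC(C)=C[C@H](OC(=O)c3ccc(OC(C)=O)cc3)[C@@H]2[C@]1(O)C(C)C | intermediate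
20 | (1R,2S,3aS,4S,8S,8aR)-2-acetoxy-1,4-dihydroxy-3a,6-dimethyl-1-(propan-2-yl)-1,2,3,3a,4,5,8,8a-octahydroazulen-8-yl 4-hydroxybenzoate | CC(=O)O[C@H]1C[C@]2(C)[C@@H](O)CC(C)=C[C@H](OC(=O)c3ccc(O)cc3)[C@@H]2[C@]1(O)C(C)C | target

Total step count: 12. Longest linear sequence: 12 (1 to 20; 3 and 15 are bought).

## Three steps most likely to fail

**Step 6.** The 7-endo closure must build a quaternary centre. It competes with plain reduction of the aldehyde, a 1,5-H shift from C6–H, C10–C4 pinacol coupling and the wrong protonation at C5.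

The fallback sets out from 9 and comes back at 11. It replaces the Sm(II) electron-transfer closure by a neutral tin-hydride chain reaction. PhSeSiMe3 (cat. ZnI2, CH2Cl2, 0 °C) adds to the aldehyde of 9 to give the O-trimethylsilyl hemiselenoacetal F1. Slow addition of Bu3SnH/AIBN (PhH, 80 °C, 5 mM) removes PhSe. The nucleophilic α-siloxyalkyl radical at C10 then closes on C1, and the C5 α-keto radical takes hydrogen from the stannane on the open face. This gives the 10-O-trimethylsilyl ether F2. Citric acid in aqueous MeOH removes only the TMS group and gives 11.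

**Step 10.** OsO4 may also attack C7=C8, or react sluggishly at the hindered C3=C4.

The fallback sets out from 14 and comes back at 19. It switches C7=C8 off electronically before the dihydroxylation.
- MnO2 (CH2Cl2, rt) oxidises only the allylic C6–OH of 14 to the C6 enone F3, whose C7=C8 is now an electron-poor enone alkene.
- Citric-acid-buffered OsO4/NMO hydroxylates C3=C4 alone from the convex face to give the enone triol F4.
- MeC(OMe)3/CSA gives the cyclic orthoacetate F5, and aqueous AcOH opens it to the 3-acetate enone F6.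
- Luche reduction (NaBH4, CeCl3, MeOH, −78 °C) delivers hydride from the convex face and gives the 6-alcohol F7.
- Acylation of F7 with 15 under the conditions of step 9 gives 19.

**Step 8.** The secondary alkyl coupling at a triflate flanked by the C5 methine may give reduction or β-hydride products.

The fallback sets out from 12 and comes back at 13. It uses an sp2–sp2 coupling followed by a selective saturation. Suzuki–Miyaura coupling of 12 with isopropenylboronic acid pinacol ester (Pd(dppf)Cl2, K3PO4, dioxane/H2O, 50 °C) gives the 4-isopropenyl triene F8. Diimide (2-nitrobenzenesulfonylhydrazide, Et3N, CH2Cl2, rt) saturates only the 1,1-disubstituted alkene and gives 13. The acid treatment of step 8 then desilylates 13.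

## Further compounds
F1 | step 6 | 3-methyl-2-[(1S,2Z)-3-methyl-5-(phenylselanyl)-1-(triethylsilyloxy)-5-(trimethylsilyloxy)pent-2-en-1-yl]cyclopent-2-en-1-one (C10 epimers) | C[Si](C)(C)OC([Se]c1ccccc1)C/C(C)=C\[C@H](O[Si](CC)(CC)CC)C1=C(C)CCC1=O
F2 | step 6 | 10-O-trimethylsilyl ether of 11 | O=C1CC[C@]2(C)[C@@H](O[Si](C)(C)C)CC(C)=C[C@H](O[Si](CC)(CC)CC)[C@H]12
F3 | step 10 | C6 ketone of 14 (10-hydroxydauca-3,7-dien-6-one) | CC(C)C1=CC[C@]2(C)[C@@H](O)CC(C)=CC(=O)[C@H]12
F4 | step 10 | 3,4,10-trihydroxydauc-7-en-6-one (3-OH and 4-OH cis to H-5) | O[C@H]1C[C@]2(C)[C@@H](O)CC(C)=CC(=O)[C@@H]2[C@]1(O)C(C)C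
F5 | step 10 | 3,4-O-(1-methoxyethylidene) cyclic orthoacetate of F4 | COC1(C)O[C@H]2C[C@]3(C)[C@@H](O)CC(C)=CC(=O)[C@@H]3[C@]2(O1)C(C)C
F6 | step 10 | 3-acetoxy-4,10-dihydroxydauc-7-en-6-one | CC(=O)O[C@H]1C[C@]2(C)[C@@H](O)CC(C)=CC(=O)[C@@H]2[C@]1(O)C(C)C
F7 | step 10 | 3-acetoxydauc-7-ene-4,6,10-triol (6S) | CC(=O)O[C@H]1C[C@]2(C)[C@@H](O)CC(C)=C[C@H](O)[C@@H]2[C@]1(O)C(C)C
F8 | step 8 | 4-isopropenyl analogue of 13 | C=C(C)C1=CC[C@]2(C)[C@@H](O)CC(C)=C[C@H](O[Si](CC)(CC)CC)[C@H]12
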